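**Retrosynthetic overview**

1. The target, a (3E,4R)-3-arylidene-4-benzyloxolan-2-one, is traced back to its bis-silyl ether (two phenolic O–Si bonds).
2. In that ether the C4–CH2(vanillyl) bond and the exocyclic C3=CH(aryl) bond are cut in one three-component operation, giving a 4-silyloxy-3-methoxybenzylzinc chloride, 3-(diethoxyphosphoryl)furan-2(5H)-one and 3-silyloxy-4,5-dimethoxybenzaldehyde.
3. Enabling feature: in the oxolan-2-one ring the stereogenic C4 is β and C3 is α to the C2 carbonyl, and C3 carries the exocyclic C=C. A phosphoryl group on C3 therefore makes C4 a doubly activated Michael terminus for the benzyl nucleophile, and the resulting phosphonoenolate olefinates the aldehyde and expels the activating group in the same flask.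
4. Ring order: no ring is built. The lactone ring is bought as diethyl (2-oxooxolan-3-yl)phosphonate and only desaturated at C3=C4 (selenoxide elimination); the two benzene rings come from vanillin and 3-hydroxy-4,5-dimethoxybenzaldehyde.
5. The single stereocentre (C4, R) is set in the key step by a chiral Cu(I) catalyst and the E alkene by the olefination; the last step only removes the silyl groups.

Key step: step 8

**Remarks**

- The SMILES is read as (3E,4R): the aryl group is trans to the lactone carbonyl, and C4 has the ranking CH2O > C3 > CH2Ar > H.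
- Salts formed by simple deprotonation of a numbered compound (with NaH, NaHMDS or LDA) are treated as that compound under the stated conditions and carry no number of their own.
- L* = (S)-1,1'-binaphthyl-2,2'-diyl N,N-bis[(R)-1-phenylethyl]phosphoramidite; both antipodes are available.
- Compounds 1, 7 and 11 are taken as commercial.

**Route**

Step 1
Reactants: 1 vanillin (4-hydroxy-3-methoxybenzaldehyde)
Product: 2 4-[(tert-butyldimethylsilyl)oxy]-3-methoxybenzaldehyde
Conditions: TBSCl, imidazole, DMF, rt
Reagents that add atoms: tert-butyldimethylsilyl chloride, CC(C)(C)[Si](C)(C)Cl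
Why: Imidazole-promoted O-silylation (silyl ether protection) of the phenol removes the acidic proton that would later quench the organozinc and the enolate, while the aldehyde is inert.

Step 2
Reactants: 2 4-[(tert-butyldimethylsilyl)oxy]-3-methoxybenzaldehyde
Product: 3 {4-[(tert-butyldimethylsilyl)oxy]-3-methoxyphenyl}methanol
Conditions: NaBH4, MeOH, 0 °C
Reagents that add atoms: none
Why: Borohydride reduction of the aryl aldehyde should give the benzylic alcohol, the aryl silyl ether being stable to NaBH4 in methanol at 0 °C.

Step 3
Reactants: 3 {4-[(tert-butyldimethylsilyl)oxy]-3-methoxyphenyl}methanol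
Product: 5 tert-butyl[4-(chloromethyl)-2-methoxyphenoxy]dimethylsilane, via benzylic mesylate 4 (not isolated)
Conditions: MsCl, Et3N, CH2Cl2, 0 °C → rt
Reagents that add atoms: methanesulfonyl chloride, CS(=O)(=O)Cl (source of the chlorine in 5)
Why: Mesylation followed by in situ nucleophilic substitution by the liberated chloride, which is fast for a para-oxygenated benzylic mesylate, should give the benzylic chloride under non-acidic conditions that spare the silyl ether.

Step 4
Reactants: 5 tert-butyl[4-(chloromethyl)-2-methoxyphenoxy]dimethylsilane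
Product: 6 {4-[(tert-butyldimethylsilyl)oxy]-3-methoxybenzyl}zinc chloride (LiCl complex, THF solution, titrated and used as such)
Conditions: Zn dust (activated with BrCH2CH2Br and TMSCl), LiCl, THF, 25 °C
Reagents that add atoms: zinc, [Zn]
Why: LiCl-assisted oxidative insertion of zinc into the benzylic C–Cl bond should give the benzylic zinc chloride with little Wurtz coupling and full tolerance of the aryl silyl ether.

Step 5
Reactants: 7 diethyl (2-oxooxolan-3-yl)phosphonate
Product: 8 rac-diethyl [2-oxo-3-(phenylselanyl)oxolan-3-yl]phosphonate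
Conditions: NaH, THF, 0 °C; then PhSeCl, 0 °C → rt
Reagents that add atoms: benzeneselenenyl chloride, Cl[Se]c1ccccc1
Why: Electrophilic α-selenenylation of the phosphonate-stabilised lactone enolate places selenium on C3, which becomes quaternary, so that the later elimination can only go toward C4.

Step 6
Reactants: 8 rac-diethyl [2-oxo-3-(phenylselanyl)oxolan-3-yl]phosphonate
Product: 10 diethyl (2-oxo-2,5-dihydrofuran-3-yl)phosphonate [3-(diethoxyphosphoryl)furan-2(5H)-one], via selenoxide 9 (not isolated)
Conditions: 30% H2O2, CH2Cl2, 0 °C → rt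
Reagents that add atoms: none
Why: Oxidation to the selenoxide and spontaneous syn-elimination (selenoxide elimination) toward the only β-hydrogens, those on C4, should give the endocyclic vinylphosphonate under mild, non-basic conditions.

Step 7
Reactants: 11 3-hydroxy-4,5-dimethoxybenzaldehyde
Product: 12 3-[(tert-butyldimethylsilyl)oxy]-4,5-dimethoxybenzaldehyde
Conditions: TBSCl, imidazole, DMF, rt
Reagents that add atoms: tert-butyldimethylsilyl chloride, CC(C)(C)[Si](C)(C)Cl
Why: Imidazole-promoted O-silylation of the phenol keeps the aldehyde partner from protonating the zinc phosphonoenolate of the key step.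

Step 8
Reactants: 6 {4-[(tert-butyldimethylsilyl)oxy]-3-methoxybenzyl}zinc chloride, 10 diethyl (2-oxo-2,5-dihydrofuran-3-yl)phosphonate, 12 3-[(tert-butyldimethylsilyl)oxy]-4,5-dimethoxybenzaldehyde
Product: 14 (3E,4R)-3-({3-[(tert-butyldimethylsilyl)oxy]-4,5-dimethoxyphenyl}methylidene)-4-({4-[(tert-butyldimethylsilyl)oxy]-3-methoxyphenyl}methyl)oxolan-2-one, via chlorozinc phosphonoenolate 13 (not isolated)
Conditions: CuTC (5 mol %), L* (10 mol %), THF–toluene, −40 °C, slow addition of 10 to 6; then 12, TMEDA, −40 → 40 °C; aq. NH4Cl
Reagents that add atoms: none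
Why: Proposed new method: a Cu(I)–phosphoramidite complex takes the benzyl group from 6, binds the C3=C4 bond of 10 and transfers the benzyl group to C4 (oxidative addition to a Cu(III) enolate, reductive elimination) to give zinc phosphonoenolate 13, which then attacks aldehyde 12 and collapses through the oxaphosphetane with loss of diethyl phosphate (Horner–Wadsworth–Emmons olefination). The closest known reaction types are the Cu/phosphoramidite-catalysed asymmetric conjugate addition of organozinc reagents to unsaturated lactones and alkylidene malonates with aldehyde trapping of the zinc enolate, and the non-asymmetric Michael addition/HWE sequence of Grignard reagents on 3-phosphoryl-2(5H)-furanones; new here are the benzylic zinc partner under ligand control and the direct olefination of the zinc enolate. No ring is closed, since the lactone is present from the start. The C4 stereocentre is set by the chiral ligand, which has to deliver the benzyl group to the Si face of C4 (C3 > C5 > H) to give the R configuration of 14, and the antipode of the ligand that does so is fixed in the first run. The step needs 1,4-addition at C4 rather than deprotonation at C5 or addition to C2=O, secured by the weakly basic Cu-bound benzyl group and the double activation of C4 by C2=O and P=O; it needs the aldehyde to meet only the enolate, secured by adding 12 after 10 is consumed; and it needs E geometry, secured by the reversible aldol-type addition that places the aryl group anti to the lactone carbonyl before phosphate is lost.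

Step 9
Reactants: 14 (3E,4R)-3-({3-[(tert-butyldimethylsilyl)oxy]-4,5-dimethoxyphenyl}methylidene)-4-({4-[(tert-butyldimethylsilyl)oxy]-3-methoxyphenyl}methyl)oxolan-2-one
Product: 15 (3E,4R)-3-[(3-hydroxy-4,5-dimethoxyphenyl)methylidene]-4-[(4-hydroxy-3-methoxyphenyl)methyl]oxolan-2-one
Conditions: TBAF, AcOH, THF, 0 °C
Reagents that add atoms: none
Why: Fluoride-mediated cleavage of both aryl silyl ethers, buffered with acetic acid so that neither phenoxide nor hydroxide opens the lactone or isomerises the alkene, should release the target, and the C4–H is not acidic, so the stereocentre is untouched.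

**Compound list**

1 | vanillin (4-hydroxy-3-methoxybenzaldehyde) | COc1cc(C=O)ccc1O | starting material
2 | 4-[(tert-butyldimethylsilyl)oxy]-3-methoxybenzaldehyde | COc1cc(C=O)ccc1O[Si](C)(C)C(C)(C)C | intermediate
3 | {4-[(tert-butyldimethylsilyl)oxy]-3-methoxyphenyl}methanol | COc1cc(CO)ccc1O[Si](C)(C)C(C)(C)C | intermediate
4 | 4-[(tert-butyldimethylsilyl)oxy]-3-methoxybenzyl methanesulfonate (not isolated) | COc1cc(COS(C)(=O)=O)ccc1O[Si](C)(C)C(C)(C)C | intermediate
5 | tert-butyl[4-(chloromethyl)-2-methoxyphenoxy]dimethylsilane | COc1cc(CCl)ccc1O[Si](C)(C)C(C)(C)C | intermediate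
6 | {4-[(tert-butyldimethylsilyl)oxy]-3-methoxybenzyl}zinc chloride (LiCl complex, THF solution) | COc1cc(C[Zn]Cl)ccc1O[Si](C)(C)C(C)(C)C | intermediate
7 | diethyl (2-oxooxolan-3-yl)phosphonate | CCOP(=O)(OCC)C1CCOC1=O | starting material
8 | rac-diethyl [2-oxo-3-(phenylselanyl)oxolan-3-yl]phosphonate | CCOP(=O)(OCC)C1([Se]c2ccccc2)CCOC1=O | intermediate
9 | diethyl [2-oxo-3-(phenylseleninyl)oxolan-3-yl]phosphonate (selenoxide, not isolated) | CCOP(=O)(OCC)C1([Se](=O)c2ccccc2)CCOC1=O | intermediate
10 | diethyl (2-oxo-2,5-dihydrofuran-3-yl)phosphonate | CCOP(=O)(OCC)C1=CCOC1=O | intermediate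
11 | 3-hydroxy-4,5-dimethoxybenzaldehyde | COc1cc(C=O)cc(O)c1OC | starting material
12 | 3-[(tert-butyldimethylsilyl)oxy]-4,5-dimethoxybenzaldehyde | COc1cc(C=O)cc(O[Si](C)(C)C(C)(C)C)c1OC | intermediate
13 | chlorozinc enolate of diethyl [(4S)-4-({4-[(tert-butyldimethylsilyl)oxy]-3-methoxyphenyl}methyl)-2-oxooxolan-3-yl]phosphonate (not isolated; same spatial arrangement at C4 as 14, the descriptor changes because the P-bearing C3 outranks C5) | COc1cc(C[C@H]2COC(O[Zn]Cl)=C2P(=O)(OCC)OCC)ccc1O[Si](C)(C)C(C)(C)C | intermediate
14 | (3E,4R)-3-({3-[(tert-butyldimethylsilyl)oxy]-4,5-dimethoxyphenyl}methylidene)-4-({4-[(tert-butyldimethylsilyl)oxy]-3-methoxyphenyl}methyl)oxolan-2-one | COc1cc(C[C@H]2COC(=O)/C2=C/c2cc(O[Si](C)(C)C(C)(C)C)c(OC)c(OC)c2)ccc1O[Si](C)(C)C(C)(C)C | intermediate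
15 | (3E,4R)-3-[(3-hydroxy-4,5-dimethoxyphenyl)methylidene]-4-[(4-hydroxy-3-methoxyphenyl)methyl]oxolan-2-one | COc1cc(C[C@H]2COC(=O)/C2=C/c2cc(O)c(OC)c(OC)c2)ccc1O | target

**Step count**

Total: 9 steps. Longest linear sequence: 6 steps (steps 1, 2, 3, 4, 8, 9).

**Steps most likely to fail**

1. Step 8 (bears "Proposed new method:"). What may go wrong: poor facial discrimination at C4, because uncatalysed addition of the benzylic zinc to the doubly activated acceptor competes with the ligand-controlled pathway, or slow olefination of the zinc phosphonoenolate. The fallback uses known chemistry (oxazolidinone-auxiliary enolate alkylation, reductive auxiliary removal with lactonisation, aldol addition and E1cB dehydration); it sets out from 5, uses 12, and returns at 14. Mono-tert-butyl succinate and (R)-4-benzyl-1,3-oxazolidin-2-one are coupled (PivCl, Et3N, LiCl, THF) to the imide (4R)-4-benzyl-3-(4-tert-butoxy-4-oxobutanoyl)-1,3-oxazolidin-2-one F1. Its sodium enolate (NaHMDS, THF, −78 °C) should be alkylated by 5 (Bu4NI) on the face away from the auxiliary benzyl group, forming the same C–CH2 bond and giving tert-butyl (3R)-4-[(4R)-4-benzyl-2-oxo-1,3-oxazolidin-3-yl]-3-({4-[(tert-butyldimethylsilyl)oxy]-3-methoxyphenyl}methyl)-4-oxobutanoate F2. LiBH4 (THF, MeOH, 0 °C) should remove the auxiliary reductively to tert-butyl (3R)-4-{4-[(tert-butyldimethylsilyl)oxy]-3-methoxyphenyl}-3-(hydroxymethyl)butanoate F3, which TsOH (cat., toluene) should close to (4R)-4-({4-[(tert-butyldimethylsilyl)oxy]-3-methoxyphenyl}methyl)oxolan-2-one F4. Deprotonation with LDA (THF, −78 °C) and addition of 12 should give the aldol adduct (4R)-3-({3-[(tert-butyldimethylsilyl)oxy]-4,5-dimethoxyphenyl}(hydroxy)methyl)-4-({4-[(tert-butyldimethylsilyl)oxy]-3-methoxyphenyl}methyl)oxolan-2-one F5 as a mixture at C3 and the carbinol carbon. MsCl/Et3N then converts it into the corresponding methanesulfonate F6, and DBU should eliminate this to the thermodynamically preferred E alkene 14.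

2. Step 6. What may go wrong: destruction of the strongly electrophilic vinylphosphonate under the aqueous oxidising conditions (conjugate addition of water or peroxide, nucleophilic epoxidation) and losses on isolation. The fallback sets out from 7 and returns at 10, replacing the oxidative syn-elimination by halogenation and base-mediated dehydrohalogenation under anhydrous, non-oxidising conditions. The sodium enolate of 7 (NaH, THF, 0 °C) is brominated with NBS to rac-diethyl (3-bromo-2-oxooxolan-3-yl)phosphonate F7, and Et3N (Et2O, rt) should eliminate HBr toward C4, as in the classical preparation of furan-2(5H)-one from the α-bromolactone, to give 10.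

3. Step 3. What may go wrong: ionisation of the electron-rich benzylic chloride during its formation or concentration, leading to self-alkylation of the arene (Friedel–Crafts oligomerisation) or loss of the silyl group. The fallback sets out from 3 and returns at 6 without any benzylic halide. Alcohol 3 is converted with PhSSPh and PBu3 (THF, rt) into tert-butyl{2-methoxy-4-[(phenylsulfanyl)methyl]phenoxy}dimethylsilane F8. Reductive lithiation of the C–S bond (lithium 4,4'-di-tert-butylbiphenylide, THF, −78 °C) should give {4-[(tert-butyldimethylsilyl)oxy]-3-methoxybenzyl}lithium F9, and ZnCl2 (THF, −78 → 0 °C) transmetalates it to 6.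

**Further compounds**

F1 | step 8 | (4R)-4-benzyl-3-(4-tert-butoxy-4-oxobutanoyl)-1,3-oxazolidin-2-one | CC(C)(C)OC(=O)CCC(=O)N1[C@H](Cc2ccccc2)COC1=O
F2 | step 8 | tert-butyl (3R)-4-[(4R)-4-benzyl-2-oxo-1,3-oxazolidin-3-yl]-3-({4-[(tert-butyldimethylsilyl)oxy]-3-methoxyphenyl}methyl)-4-oxobutanoate | COc1cc(C[C@H](CC(=O)OC(C)(C)C)C(=O)N2[C@H](Cc3ccccc3)COC2=O)ccc1O[Si](C)(C)C(C)(C)C
F3 | step 8 | tert-butyl (3R)-4-{4-[(tert-butyldimethylsilyl)oxy]-3-methoxyphenyl}-3-(hydroxymethyl)butanoate | COc1cc(C[C@H](CC(=O)OC(C)(C)C)CO)ccc1O[Si](C)(C)C(C)(C)C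
F4 | step 8 | (4R)-4-({4-[(tert-butyldimethylsilyl)oxy]-3-methoxyphenyl}methyl)oxolan-2-one | COc1cc(C[C@H]2COC(=O)C2)ccc1O[Si](C)(C)C(C)(C)C
F5 | step 8 | (4R)-3-({3-[(tert-butyldimethylsilyl)oxy]-4,5-dimethoxyphenyl}(hydroxy)methyl)-4-({4-[(tert-butyldimethylsilyl)oxy]-3-methoxyphenyl}methyl)oxolan-2-one (mixture at C3 and the carbinol carbon) | COc1cc(C[C@H]2COC(=O)C2C(O)c2cc(O[Si](C)(C)C(C)(C)C)c(OC)c(OC)c2)ccc1O[Si](C)(C)C(C)(C)C
F6 | step 8 | methanesulfonate of F5 | COc1cc(C[C@H]2COC(=O)C2C(OS(C)(=O)=O)c2cc(O[Si](C)(C)C(C)(C)C)c(OC)c(OC)c2)ccc1O[Si](C)(C)C(C)(C)C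
F7 | step 6 | rac-diethyl (3-bromo-2-oxooxolan-3-yl)phosphonate | CCOP(=O)(OCC)C1(Br)CCOC1=O
F8 | step 3 | tert-butyl{2-methoxy-4-[(phenylsulfanyl)methyl]phenoxy}dimethylsilane | COc1cc(CSc2ccccc2)ccc1O[Si](C)(C)C(C)(C)C
F9 | step 3 | {4-[(tert-butyldimethylsilyl)oxy]-3-methoxybenzyl}lithium | COc1cc(C[Li])ccc1O[Si](C)(C)C(C)(C)C
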